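**Plan** (labdane numbering: ring A = C1–C5/C10, ring B = C5–C10, side chain C11–C16)
- Retrosynthesis: the side chain is cut at C12–C13 (B-alkyl Suzuki) into a butenolide vinyl iodide and a 9-vinyl-Δ8-decalin. The vinyl group is cut at C9–C11 (enol triflate of a trans-decal-9-one). Ring B is then cut at C7–C8 and C5–C6, which removes a C6–C7 ethylene unit and leaves a ring-A 1,3-diketone.
- Enabling feature: in ring B, C8 is the only enolisable carbon of that diketone because C10 is quaternary. C5 lies between the quaternary carbons C4 and C10, so its ketone cannot enolise and can only accept a Wittig closure. A vinylphosphonium salt therefore serves as the C6–C7 unit (Michael addition at C8, intramolecular Wittig at C5).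
- Forward: ring A is bought; C10 is set by Pd-catalysed decarboxylative allylation and the allyl group is trimmed to propanoyl; ring B is annulated in one operation. The helpers left by the annulation (C5=C6 unsaturation, C9 carbonyl) are removed by hydrogenation and by triflation/vinylation.
- The side chain (C13–C16 with the butenolide) is built from but-2-yne-1,4-diol and dihydroxyacetone acetonide and is joined last.
- Stereochemistry: C10 from the (R)-t-Bu-PHOX ligand; C5 from hydrogenation anti to the axial methyl groups (trans-decalin); the furanone C5 from a RAMP-hydrazone alkylation; the E-alkene from trans-hydroalumination/iodination and a stereoretentive coupling.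

Key step: step 7

Assumption: the (R)-ligand is taken to give (R)-4 and the RAMP hydrazone the (4R)-dioxanone, each the mirror image of the established sense for the (S)-ligand and the SAMP hydrazone; if a sense were opposite, the other enantiomer of ligand or auxiliary would be used.

Step 1
Reactants: 1 2,2,6-trimethylcyclohexan-1-one
Product: 3 allyl 2,6,6-trimethylcyclohex-1-en-1-yl carbonate, via lithium enolate 2 (not isolated)
Conditions: LiHMDS, THF, 0 °C; then allyl chloroformate, −78 °C → rt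
Reagents that add atoms: allyl chloroformate C=CCOC(Cl)=O
Why: The only α-hydrogen is removed and the hindered tetrasubstituted lithium enolate is O-acylated (enol carbonate formation), which fixes the enolate regiochemistry for step 2.

Step 2
Reactants: 3 allyl 2,6,6-trimethylcyclohex-1-en-1-yl carbonate
Product: 4 (R)-2-allyl-2,6,6-trimethylcyclohexan-1-one
Conditions: Pd2(dba)3 (2.5 mol %), (R)-t-Bu-PHOX (6 mol %), THF, 25 °C
Reagents that add atoms: none
Why: Decarboxylative asymmetric Tsuji allylation; the Pd-allyl/enolate pair formed after loss of CO2 should recombine under ligand control and set the quaternary carbon (later C10).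

Step 3
Reactants: 4 (R)-2-allyl-2,6,6-trimethylcyclohexan-1-one
Product: 5 (R,E)-2,6,6-trimethyl-2-(prop-1-en-1-yl)cyclohexan-1-one
Conditions: PdCl2(MeCN)2 (5 mol %), toluene, 70 °C
Reagents that add atoms: none
Why: Pd-hydride alkene isomerisation moves the terminal double bond by one position to the more stable (E)-propenyl group and cannot go further because the next carbon is quaternary.

Step 4
Reactants: 5 (R,E)-2,6,6-trimethyl-2-(prop-1-en-1-yl)cyclohexan-1-one
Product: 7 (R)-1,3,3-trimethyl-2-oxocyclohexane-1-carbaldehyde, via secondary ozonide 6 (not isolated)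
Conditions: O3, CH2Cl2, −78 °C; then PPh3, −78 °C → rt
Reagents that add atoms: ozone [O-][O+]=O
Why: Ozonolysis with reductive work-up cleaves the propenyl C=C and leaves the formyl carbon (later C9) on the quaternary centre; the ketone is inert.

Step 5
Reactants: 7 (R)-1,3,3-trimethyl-2-oxocyclohexane-1-carbaldehyde
Product: 8 (2R)-2-(1-hydroxypropyl)-2,6,6-trimethylcyclohexan-1-one (both carbinol epimers)
Conditions: EtMgBr (1.1 equiv), Et2O, −78 °C; aq. NH4Cl
Reagents that add atoms: ethylmagnesium bromide CC[Mg]Br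
Why: Grignard addition should be chemoselective for the aldehyde because the ring ketone is flanked by two quaternary carbons; the carbinol configuration is irrelevant since it is oxidised next.

Step 6
Reactants: 8 (2R)-2-(1-hydroxypropyl)-2,6,6-trimethylcyclohexan-1-one
Product: 9 (R)-2,6,6-trimethyl-2-propanoylcyclohexan-1-one
Conditions: Dess–Martin periodinane, CH2Cl2, rt
Reagents that add atoms: none
Why: Dess–Martin oxidation gives the 1,3-diketone under near-neutral conditions that avoid retro-aldol cleavage at the quaternary carbon.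

Step 7
Reactants: 9 (R)-2,6,6-trimethyl-2-propanoylcyclohexan-1-one; 10 triphenyl(vinyl)phosphonium bromide
Product: 13 (8aS)-2,5,5,8a-tetramethyl-3,5,6,7,8,8a-hexahydronaphthalen-1(2H)-one (C2 epimers), via potassium enolate 11 (not isolated), via phosphorus ylide 12 (not isolated)
Conditions: KHMDS (1.05 equiv), THF, −78 °C; 10 (1.2 equiv), −78 °C → rt; then toluene, 100 °C
Reagents that add atoms: none
Why: The potassium enolate 11, which can form only at C8, adds in Michael fashion to the vinylphosphonium salt (C7–C8 bond), and the resulting non-stabilised ylide 12 closes on the C5 ketone through an oxaphosphetane that collapses to the C5=C6 alkene and triphenylphosphine oxide. The closest known reaction type is the Michael addition/intramolecular Wittig annulation of keto enolates with vinyltriphenylphosphonium bromide (Schweizer's reagent). Ring B is closed in the Wittig stage by 6-exo-trig attack of the ylide carbon C6 on the C5 carbonyl; attack on the C9 carbonyl would need a four-membered ring. No stereocentre of the target is created here: C10 is carried through unchanged, the C8 methine forms as a mixture that is erased in step 9, and C5 is set in step 8. The step needs C- rather than O-alkylation of the enolate and ring closure without proton scrambling or a second Michael addition; the soft phosphonium acceptor, the exact stoichiometry of base and the lower basicity of the ylide relative to a ketone enolate should secure this, while heat is used to overcome the hindrance of the ketone between C4 and C10.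

Step 8
Reactants: 13 (8aS)-2,5,5,8a-tetramethyl-3,5,6,7,8,8a-hexahydronaphthalen-1(2H)-one
Product: 14 (4aS,8aS)-2,5,5,8a-tetramethyloctahydronaphthalen-1(2H)-one (C2 epimers)
Conditions: H2 (4 atm), 10% Pd/C, EtOAc, rt
Reagents that add atoms: none
Why: Heterogeneous syn-hydrogenation of the trisubstituted C5=C6 alkene should occur from the face opposite the axial C10 methyl and the cis C4 methyl, as is usual for 4,4,10-trimethyl-Δ5-octalins, setting C5 as (S) and the trans ring fusion.

Step 9
Reactants: 14 (4aS,8aS)-2,5,5,8a-tetramethyloctahydronaphthalen-1(2H)-one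
Product: 16 (4aS,8aS)-2,5,5,8a-tetramethyl-3,4,4a,5,6,7,8,8a-octahydronaphthalen-1-yl trifluoromethanesulfonate, via potassium enolate 15 (not isolated)
Conditions: KHMDS, THF, −78 → 0 °C; then PhNTf2, −78 °C → rt
Reagents that add atoms: N-phenylbis(trifluoromethanesulfonimide) O=S(=O)(N(c1ccccc1)S(=O)(=O)C(F)(F)F)C(F)(F)F
Why: Enolisation is possible only toward C8 because C10 is quaternary, so O-triflation gives a single tetrasubstituted enol triflate and both C8 epimers converge.

Step 10
Reactants: 16 (4aS,8aS)-2,5,5,8a-tetramethyl-3,4,4a,5,6,7,8,8a-octahydronaphthalen-1-yl trifluoromethanesulfonate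
Product: 17 (4aS,8aS)-1-ethenyl-2,5,5,8a-tetramethyl-3,4,4a,5,6,7,8,8a-octahydronaphthalene
Conditions: tributyl(vinyl)stannane, Pd(PPh3)4 (5 mol %), LiCl, THF, reflux
Reagents that add atoms: tributyl(vinyl)stannane C=C[Sn](CCCC)(CCCC)CCCC
Why: Stille coupling of the enol triflate forms the C9–C11 bond and leaves the C8=C9 double bond in place.

Step 11
Reactants: 18 but-2-yne-1,4-diol
Product: 19 4-{[tert-butyl(dimethyl)silyl]oxy}but-2-yn-1-ol
Conditions: TBSCl (1 equiv), imidazole, DMF, 0 °C → rt, 18 in excess (3 equiv)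
Reagents that add atoms: tert-butyldimethylsilyl chloride CC(C)(C)[Si](C)(C)Cl
Why: Silylation of the symmetrical diol used in excess should give mainly the mono-ether, which differentiates the two ends of the C4 unit.

Step 12
Reactants: 19 4-{[tert-butyl(dimethyl)silyl]oxy}but-2-yn-1-ol
Product: 21 (Z)-4-{[tert-butyl(dimethyl)silyl]oxy}-3-iodobut-2-en-1-ol, via sodium alkenylalanate 20 (not isolated)
Conditions: Red-Al, THF, 0 °C → rt; EtOAc; then I2, −78 → 0 °C
Reagents that add atoms: iodine II
Why: Hydroxyl-directed trans-hydroalumination puts hydride on the alkyne carbon next to the free carbinol and aluminium on the distal carbon, and iodination with retention gives the (Z)-iodoalkene that fixes the geometry of the later C13=C14 alkene.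

Step 13
Reactants: 21 (Z)-4-{[tert-butyl(dimethyl)silyl]oxy}-3-iodobut-2-en-1-ol
Product: 22 (Z)-[(4-bromo-2-iodobut-2-en-1-yl)oxy](tert-butyl)dimethylsilane
Conditions: CBr4, PPh3, CH2Cl2, 0 °C
Reagents that add atoms: carbon tetrabromide BrC(Br)(Br)Br
Why: Appel bromination converts the primary allylic alcohol by SN2 without allylic transposition; vinyl iodide and silyl ether are untouched.

Step 14
Reactants: 23 2,2-dimethyl-1,3-dioxan-5-one; 24 (R)-1-amino-2-(methoxymethyl)pyrrolidine (RAMP)
Product: 25 (R)-N-(2,2-dimethyl-1,3-dioxan-5-ylidene)-2-(methoxymethyl)pyrrolidin-1-amine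
Conditions: benzene, reflux, Dean–Stark
Reagents that add atoms: none
Why: Condensation of the ketone with the hydrazine gives the chiral hydrazone of the dihydroxyacetone equivalent.

Step 15
Reactants: 25 (R)-N-(2,2-dimethyl-1,3-dioxan-5-ylidene)-2-(methoxymethyl)pyrrolidin-1-amine; 22 (Z)-[(4-bromo-2-iodobut-2-en-1-yl)oxy](tert-butyl)dimethylsilane
Product: 27 (R)-N-[(4R)-4-[(2Z)-4-{[tert-butyl(dimethyl)silyl]oxy}-3-iodobut-2-en-1-yl]-2,2-dimethyl-1,3-dioxan-5-ylidene]-2-(methoxymethyl)pyrrolidin-1-amine, via lithium azaenolate 26 (not isolated)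
Conditions: t-BuLi (1.05 equiv), THF, −78 °C; then 22, −100 °C → rt
Reagents that add atoms: none
Why: Enders RAMP-hydrazone alkylation; the chelated lithium azaenolate should be alkylated by the allylic bromide on the face dictated by the methoxymethylpyrrolidine auxiliary, setting the later furanone C5 as (R).

Step 16
Reactants: 27 (R)-N-[(4R)-4-[(2Z)-4-{[tert-butyl(dimethyl)silyl]oxy}-3-iodobut-2-en-1-yl]-2,2-dimethyl-1,3-dioxan-5-ylidene]-2-(methoxymethyl)pyrrolidin-1-amine
Product: 28 (3R,5Z)-1,3,7-trihydroxy-6-iodohept-5-en-2-one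
Conditions: aq. HCl (3 M), THF, 0 °C → rt; neutralisation
Reagents that add atoms: water O
Why: Acid hydrolysis removes hydrazone, acetonide and silyl ether in one operation; the α-stereocentre of the ketose-like product should survive because no base is present.

Step 17
Reactants: 28 (3R,5Z)-1,3,7-trihydroxy-6-iodohept-5-en-2-one
Product: 29 (3R,5Z)-1,7-bis{[tert-butyl(dimethyl)silyl]oxy}-3-hydroxy-6-iodohept-5-en-2-one
Conditions: TBSCl (2.1 equiv), imidazole, DMF, −20 °C
Reagents that add atoms: tert-butyldimethylsilyl chloride CC(C)(C)[Si](C)(C)Cl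
Why: The two primary hydroxyls should silylate much faster than the secondary α-ketol hydroxyl, which leaves exactly the oxygen needed for the lactone free.

Step 18
Reactants: 29 (3R,5Z)-1,7-bis{[tert-butyl(dimethyl)silyl]oxy}-3-hydroxy-6-iodohept-5-en-2-one
Product: 31 (5R)-4-({[tert-butyl(dimethyl)silyl]oxy}methyl)-5-[(2Z)-4-{[tert-butyl(dimethyl)silyl]oxy}-3-iodobut-2-en-1-yl]furan-2(5H)-one, via ester ylide 30 (not isolated)
Conditions: Ph3P=C=C=O (1.2 equiv), toluene, 90 °C
Reagents that add atoms: (triphenylphosphoranylidene)ketene O=C=C=P(c1ccccc1)(c1ccccc1)c1ccccc1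
Why: Bestmann butenolide synthesis; the free hydroxyl adds to the cumulated ylide and the stabilised ester ylide closes on the neighbouring ketone by intramolecular Wittig reaction, without touching the stereocentre.

Step 19
Reactants: 17 (4aS,8aS)-1-ethenyl-2,5,5,8a-tetramethyl-3,4,4a,5,6,7,8,8a-octahydronaphthalene; 31 (5R)-4-({[tert-butyl(dimethyl)silyl]oxy}methyl)-5-[(2Z)-4-{[tert-butyl(dimethyl)silyl]oxy}-3-iodobut-2-en-1-yl]furan-2(5H)-one
Product: 33 (5R)-4-({[tert-butyl(dimethyl)silyl]oxy}methyl)-5-{(2E)-3-({[tert-butyl(dimethyl)silyl]oxy}methyl)-5-[(4aS,8aS)-2,5,5,8a-tetramethyl-3,4,4a,5,6,7,8,8a-octahydronaphthalen-1-yl]pent-2-en-1-yl}furan-2(5H)-one, via alkylborane 32 (not isolated)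
Conditions: 9-BBN (1.3 equiv), THF, rt; H2O; then 31, Pd(dppf)Cl2 (5 mol %), AsPh3, Cs2CO3, DMF/H2O, rt
Reagents that add atoms: none
Why: Anti-Markovnikov hydroboration of the terminal vinyl group (the tetrasubstituted ring alkene is inert) followed by B-alkyl Suzuki–Miyaura coupling with the vinyl iodide, with retention of geometry, forms C12–C13 and the E-alkene.

Step 20
Reactants: 33 (5R)-4-({[tert-butyl(dimethyl)silyl]oxy}methyl)-5-{(2E)-3-({[tert-butyl(dimethyl)silyl]oxy}methyl)-5-[(4aS,8aS)-2,5,5,8a-tetramethyl-3,4,4a,5,6,7,8,8a-octahydronaphthalen-1-yl]pent-2-en-1-yl}furan-2(5H)-one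
Product: 34 (5R)-4-(hydroxymethyl)-5-{(2E)-3-(hydroxymethyl)-5-[(4aS,8aS)-2,5,5,8a-tetramethyl-3,4,4a,5,6,7,8,8a-octahydronaphthalen-1-yl]pent-2-en-1-yl}furan-2(5H)-one
Conditions: HF·pyridine, pyridine/THF, 0 °C → rt
Reagents that add atoms: none
Why: Fluoride-mediated desilylation under mildly acidic conditions should free both primary alcohols without epimerising or opening the butenolide.

**Compound list**
1 | 2,2,6-trimethylcyclohexan-1-one | CC1CCCC(C)(C)C1=O | starting material
2 | lithium 2,6,6-trimethylcyclohex-1-en-1-olate | [Li+].[O-]C1=C(C)CCCC1(C)C | intermediate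
3 | allyl 2,6,6-trimethylcyclohex-1-en-1-yl carbonate | C=CCOC(=O)OC1=C(C)CCCC1(C)C | intermediate
4 | (R)-2-allyl-2,6,6-trimethylcyclohexan-1-one | C=CC[C@@]1(C)CCCC(C)(C)C1=O | intermediate
5 | (R,E)-2,6,6-trimethyl-2-(prop-1-en-1-yl)cyclohexan-1-one | C/C=C/[C@@]1(C)CCCC(C)(C)C1=O | intermediate
6 | secondary ozonide of 5 (3-methyl-5-[(1R)-1,3,3-trimethyl-2-oxocyclohexyl]-1,2,4-trioxolane) | CC1OOC(O1)[C@@]2(C)CCCC(C)(C)C2=O | intermediate
7 | (R)-1,3,3-trimethyl-2-oxocyclohexane-1-carbaldehyde | O=C[C@@]1(C)CCCC(C)(C)C1=O | intermediate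
8 | (2R)-2-(1-hydroxypropyl)-2,6,6-trimethylcyclohexan-1-one | CCC(O)[C@@]1(C)CCCC(C)(C)C1=O | intermediate
9 | (R)-2,6,6-trimethyl-2-propanoylcyclohexan-1-one | CCC(=O)[C@@]1(C)CCCC(C)(C)C1=O | intermediate
10 | triphenyl(vinyl)phosphonium bromide | C=C[P+](c1ccccc1)(c1ccccc1)c1ccccc1.[Br-] | starting material
11 | potassium 1-[(1R)-1,3,3-trimethyl-2-oxocyclohexyl]prop-1-en-1-olate | CC=C([O-])[C@@]1(C)CCCC(C)(C)C1=O.[K+] | intermediate
12 | (2R)-2,6,6-trimethyl-2-[2-methyl-4-(triphenyl-λ5-phosphanylidene)butanoyl]cyclohexan-1-one | CC(CC=P(c1ccccc1)(c1ccccc1)c1ccccc1)C(=O)[C@@]1(C)CCCC(C)(C)C1=O | intermediate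
13 | (8aS)-2,5,5,8a-tetramethyl-3,5,6,7,8,8a-hexahydronaphthalen-1(2H)-one | CC1C(=O)[C@@]2(C)CCCC(C)(C)C2=CC1 | intermediate
14 | (4aS,8aS)-2,5,5,8a-tetramethyloctahydronaphthalen-1(2H)-one | CC1C(=O)[C@@]2(C)CCCC(C)(C)[C@@H]2CC1 | intermediate
15 | potassium (4aS,8aS)-2,5,5,8a-tetramethyl-3,4,4a,5,6,7,8,8a-octahydronaphthalen-1-olate | CC1=C([O-])[C@@]2(C)CCCC(C)(C)[C@@H]2CC1.[K+] | intermediate
16 | (4aS,8aS)-2,5,5,8a-tetramethyl-3,4,4a,5,6,7,8,8a-octahydronaphthalen-1-yl trifluoromethanesulfonate | CC1=C(OS(=O)(=O)C(F)(F)F)[C@@]2(C)CCCC(C)(C)[C@@H]2CC1 | intermediate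
17 | (4aS,8aS)-1-ethenyl-2,5,5,8a-tetramethyl-3,4,4a,5,6,7,8,8a-octahydronaphthalene | CC1=C(C=C)[C@@]2(C)CCCC(C)(C)[C@@H]2CC1 | intermediate
18 | but-2-yne-1,4-diol | OCC#CCO | starting material
19 | 4-{[tert-butyl(dimethyl)silyl]oxy}but-2-yn-1-ol | OCC#CCO[Si](C)(C)C(C)(C)C | intermediate
20 | sodium cyclic alkenylalanate from 19 and Red-Al | COCCO[Al-]1(OCCOC)OCC=C1CO[Si](C)(C)C(C)(C)C.[Na+] | intermediate
21 | (Z)-4-{[tert-butyl(dimethyl)silyl]oxy}-3-iodobut-2-en-1-ol | OC/C=C(\I)CO[Si](C)(C)C(C)(C)C | intermediate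
22 | (Z)-[(4-bromo-2-iodobut-2-en-1-yl)oxy](tert-butyl)dimethylsilane | BrC/C=C(\I)CO[Si](C)(C)C(C)(C)C | intermediate
23 | 2,2-dimethyl-1,3-dioxan-5-one | CC1(C)OCC(=O)CO1 | starting material
24 | (R)-1-amino-2-(methoxymethyl)pyrrolidine (RAMP) | COC[C@H]1CCCN1N | starting material
25 | (R)-N-(2,2-dimethyl-1,3-dioxan-5-ylidene)-2-(methoxymethyl)pyrrolidin-1-amine | COC[C@H]1CCCN1N=C1COC(C)(C)OC1 | intermediate
26 | lithium azaenolate of 25 | COC[C@H]1CCCN1[N-]C1=COC(C)(C)OC1.[Li+] | intermediate
27 | (R)-N-[(4R)-4-[(2Z)-4-{[tert-butyl(dimethyl)silyl]oxy}-3-iodobut-2-en-1-yl]-2,2-dimethyl-1,3-dioxan-5-ylidene]-2-(methoxymethyl)pyrrolidin-1-amine | COC[C@H]1CCCN1N=C1COC(C)(C)O[C@@H]1C/C=C(\I)CO[Si](C)(C)C(C)(C)C | intermediate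
28 | (3R,5Z)-1,3,7-trihydroxy-6-iodohept-5-en-2-one | OCC(=O)[C@H](O)C/C=C(\I)CO | intermediate
29 | (3R,5Z)-1,7-bis{[tert-butyl(dimethyl)silyl]oxy}-3-hydroxy-6-iodohept-5-en-2-one | CC(C)(C)[Si](C)(C)OCC(=O)[C@H](O)C/C=C(\I)CO[Si](C)(C)C(C)(C)C | intermediate
30 | (triphenyl-λ5-phosphanylidene)acetate ester of 29 | CC(C)(C)[Si](C)(C)OCC(=O)[C@H](OC(=O)C=P(c1ccccc1)(c1ccccc1)c1ccccc1)C/C=C(\I)CO[Si](C)(C)C(C)(C)C | intermediate
31 | (5R)-4-({[tert-butyl(dimethyl)silyl]oxy}methyl)-5-[(2Z)-4-{[tert-butyl(dimethyl)silyl]oxy}-3-iodobut-2-en-1-yl]furan-2(5H)-one | CC(C)(C)[Si](C)(C)OC/C(I)=C/C[C@H]1OC(=O)C=C1CO[Si](C)(C)C(C)(C)C | intermediate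
32 | 9-{2-[(4aS,8aS)-2,5,5,8a-tetramethyl-3,4,4a,5,6,7,8,8a-octahydronaphthalen-1-yl]ethyl}-9-borabicyclo[3.3.1]nonane | CC1=C(CCB3C4CCCC3CCC4)[C@@]2(C)CCCC(C)(C)[C@@H]2CC1 | intermediate
33 | (5R)-4-({[tert-butyl(dimethyl)silyl]oxy}methyl)-5-{(2E)-3-({[tert-butyl(dimethyl)silyl]oxy}methyl)-5-[(4aS,8aS)-2,5,5,8a-tetramethyl-3,4,4a,5,6,7,8,8a-octahydronaphthalen-1-yl]pent-2-en-1-yl}furan-2(5H)-one | CC1=C(CC/C(=C\C[C@H]2OC(=O)C=C2CO[Si](C)(C)C(C)(C)C)CO[Si](C)(C)C(C)(C)C)[C@@]2(C)CCCC(C)(C)[C@@H]2CC1 | intermediate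
34 | (5R)-4-(hydroxymethyl)-5-{(2E)-3-(hydroxymethyl)-5-[(4aS,8aS)-2,5,5,8a-tetramethyl-3,4,4a,5,6,7,8,8a-octahydronaphthalen-1-yl]pent-2-en-1-yl}furan-2(5H)-one | CC1=C(CC/C(=C\C[C@H]2OC(=O)C=C2CO)CO)[C@@]2(C)CCCC(C)(C)[C@@H]2CC1 | target

**Step count:** 20 steps in total. Longest linear sequence: 12 steps (steps 1–10, 19, 20); the side-chain branch is steps 11–18.

**Steps most likely to fail**

1. Step 7 (ring-B annulation). Process at risk: the ylide may fail to olefinate the C5 ketone, which is flanked by two quaternary carbons, so that proton exchange and a second Michael addition take over. The fallback sets out from 9 and comes back at 13. The potassium enolate 11 is C-allylated with allyl bromide to give (2R)-2,6,6-trimethyl-2-(2-methylpent-4-enoyl)cyclohexan-1-one F1. Ozonolysis with dimethyl sulfide work-up gives 3-methyl-4-oxo-4-[(1R)-1,3,3-trimethyl-2-oxocyclohexyl]butanal F2. An intramolecular McMurry coupling (TiCl3(DME)1.5, Zn–Cu, DME, reflux, slow addition) then joins the aldehyde carbon to the C5 carbonyl carbon, the only ketone it can reach through a six-membered ring, and returns 13. The two ring-B bonds are then made in separate operations.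

2. Step 19 (fragment union). Process at risk: base-mediated γ-deprotonation of the butenolide during the coupling, leading to epimerisation at the furanone C5 or lactone opening. The fallback sets out from 27 and the alkylborane 32 and comes back at 33. Borane 32 is coupled under the same catalyst with the base-stable vinyl iodide 27 to give (R)-N-[(4R)-4-{(2E)-3-({[tert-butyl(dimethyl)silyl]oxy}methyl)-5-[(4aS,8aS)-2,5,5,8a-tetramethyl-3,4,4a,5,6,7,8,8a-octahydronaphthalen-1-yl]pent-2-en-1-yl}-2,2-dimethyl-1,3-dioxan-5-ylidene]-2-(methoxymethyl)pyrrolidin-1-amine F3. Acid hydrolysis as in step 16 gives (3R,5E)-1,3-dihydroxy-6-(hydroxymethyl)-8-[(4aS,8aS)-2,5,5,8a-tetramethyl-3,4,4a,5,6,7,8,8a-octahydronaphthalen-1-yl]oct-5-en-2-one F4. Silylation of the two primary hydroxyls as in step 17 gives the bis-silyl ether of F4 at O1 and at the hydroxymethyl oxygen F5. The Bestmann ylide then closes the butenolide on the complete skeleton and gives 33, so the lactone never meets the coupling base.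

3. Step 10 (vinylation). Process at risk: slow oxidative addition and transmetalation at the tetrasubstituted enol triflate next to quaternary C10, with competing S–O cleavage back to the ketone. The fallback sets out from 14 and comes back at 17. Vinylmagnesium bromide with anhydrous CeCl3 (THF, −78 → 0 °C) adds to ketone 14 to give (4aS,8aS)-1-ethenyl-2,5,5,8a-tetramethyldecahydronaphthalen-1-ol F6. Acid-catalysed dehydration (p-TsOH cat., benzene, 60 °C) can eliminate only toward C8 because C10 is quaternary, and gives the conjugated diene 17.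

**Further compounds**
F1 | step 7 | (2R)-2,6,6-trimethyl-2-(2-methylpent-4-enoyl)cyclohexan-1-one | C=CCC(C)C(=O)[C@@]1(C)CCCC(C)(C)C1=O
F2 | step 7 | 3-methyl-4-oxo-4-[(1R)-1,3,3-trimethyl-2-oxocyclohexyl]butanal | O=CCC(C)C(=O)[C@@]1(C)CCCC(C)(C)C1=O
F3 | step 19 | (R)-N-[(4R)-4-{(2E)-3-({[tert-butyl(dimethyl)silyl]oxy}methyl)-5-[(4aS,8aS)-2,5,5,8a-tetramethyl-3,4,4a,5,6,7,8,8a-octahydronaphthalen-1-yl]pent-2-en-1-yl}-2,2-dimethyl-1,3-dioxan-5-ylidene]-2-(methoxymethyl)pyrrolidin-1-amine | CC1=C(CC/C(=C\C[C@H]2OC(C)(C)OCC2=NN2CCC[C@@H]2COC)CO[Si](C)(C)C(C)(C)C)[C@@]2(C)CCCC(C)(C)[C@@H]2CC1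
F4 | step 19 | (3R,5E)-1,3-dihydroxy-6-(hydroxymethyl)-8-[(4aS,8aS)-2,5,5,8a-tetramethyl-3,4,4a,5,6,7,8,8a-octahydronaphthalen-1-yl]oct-5-en-2-one | CC1=C(CC/C(=C\C[C@@H](O)C(=O)CO)CO)[C@@]2(C)CCCC(C)(C)[C@@H]2CC1
F5 | step 19 | (3R,5E)-1-{[tert-butyl(dimethyl)silyl]oxy}-6-({[tert-butyl(dimethyl)silyl]oxy}methyl)-3-hydroxy-8-[(4aS,8aS)-2,5,5,8a-tetramethyl-3,4,4a,5,6,7,8,8a-octahydronaphthalen-1-yl]oct-5-en-2-one | CC1=C(CC/C(=C\C[C@@H](O)C(=O)CO[Si](C)(C)C(C)(C)C)CO[Si](C)(C)C(C)(C)C)[C@@]2(C)CCCC(C)(C)[C@@H]2CC1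
F6 | step 10 | (4aS,8aS)-1-ethenyl-2,5,5,8a-tetramethyldecahydronaphthalen-1-ol | CC1C(O)(C=C)[C@@]2(C)CCCC(C)(C)[C@@H]2CC1
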